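**Assumption:** the target has no stereocentres, so "single enantiomer" is taken to mean the single (E)-enone geometric isomer; this is the only stereo-element to control.

## Retrosynthetic overview
1. No rings are formed: both benzene rings are purchased (2,4-dihydroxyacetophenone and 4-hydroxybenzaldehyde).
2. Disconnect the enone Cα=Cβ bond (Claisen–Schmidt) into a 3,5-diprenylated resacetophenone and a 4-oxygenated benzaldehyde.
3. Disconnect both aryl–prenyl bonds to 2,4-dihydroxyacetophenone and prenyl bromide (direct phenoxide C-prenylation at C3 and C5).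
4. MOM ethers mask the 4′-OH and 4-OH during the basic condensation; mild acid removes them last.

## Route

**Step 1**
Reactants: **1** 2,4-dihydroxyacetophenone; **2** prenyl bromide (1-bromo-3-methylbut-2-ene)
Product: **3** 1-[2,4-dihydroxy-3,5-bis(3-methylbut-2-en-1-yl)phenyl]ethan-1-one
Conditions: **2** (2.5 equiv, added slowly), 10% aq KOH (3 equiv), N2, 0 °C → rt, 12 h; acidify to pH 5; chromatography. Expect roughly 15–25% (estimate); recovered 3-prenyl and 5-prenyl mono-C-alkylated ketones are resubmitted.
Reagents that add atoms: prenyl bromide, CC(C)=CCBr (two equivalents incorporated)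
Why: Phenoxide C-alkylation (nuclear prenylation) of the ambident resorcinolate in water, where solvation of O⁻ favours attack through carbon, and C3 and C5 are the only ring positions activated by the oxygens, so both mono-prenyl intermediates converge on **3**.

**Step 2**
Reactants: **3**; **4** chloromethyl methyl ether (MOMCl)
Product: **5** 1-[2-hydroxy-4-(methoxymethoxy)-3,5-bis(3-methylbut-2-en-1-yl)phenyl]ethan-1-one
Conditions: MOMCl (1.3 equiv), K2CO3 (2 equiv), acetone, 0 °C → rt
Reagents that add atoms: MOMCl, COCCl
Why: Williamson-type O-alkylation that is selective for the more acidic, non-chelated 4-OH, because the 2-OH is held in a hydrogen bond to the ketone and stays free.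

**Step 3**
Reactants: **6** 4-hydroxybenzaldehyde; **4** MOMCl
Product: **7** 4-(methoxymethoxy)benzaldehyde
Conditions: MOMCl (1.2 equiv), iPr2NEt, CH2Cl2, 0 °C → rt
Reagents that add atoms: MOMCl, COCCl
Why: Simple phenol O-alkylation (acetal ether formation) that stops the aldehyde from becoming an unreactive 4-oxidobenzaldehyde under the basic condensation. (**7** is also catalogue-available from some suppliers.)

**Step 4**
Reactants: **5**; **7**
Product: **8** (E)-1-[2-hydroxy-4-(methoxymethoxy)-3,5-bis(3-methylbut-2-en-1-yl)phenyl]-3-[4-(methoxymethoxy)phenyl]prop-2-en-1-one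
Conditions: KOH (10 equiv, 50% aq), EtOH, 0 °C → rt, 24–48 h; quench at 0 °C to pH 5–6 with dilute AcOH
Reagents that add atoms: none (both reactants are numbered; water is lost)
Why: Claisen–Schmidt aldol condensation with E1cB dehydration, which gives the thermodynamically favoured (E)-enone exclusively; MOM ethers and prenyl groups are inert to hydroxide.

**Step 5**
Reactants: **8**
Product: **9** (target) (E)-1-[2,4-dihydroxy-3,5-bis(3-methylbut-2-en-1-yl)phenyl]-3-(4-hydroxyphenyl)prop-2-en-1-one
Conditions: 3 M aq HCl, MeOH, rt → 45 °C, TLC-monitored (1–3 h); NaHCO3 quench as soon as complete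
Reagents that add atoms: none
Why: Acid-catalysed acetal (MOM) hydrolysis, which is faster than protonation of the trisubstituted prenyl alkenes or acid-catalysed chalcone-to-flavanone cyclisation under these mild conditions, so the (E)-enone and both prenyl groups are retained.

## Compound list
1 | 2,4-dihydroxyacetophenone | CC(=O)c1ccc(O)cc1O | starting material
2 | prenyl bromide (1-bromo-3-methylbut-2-ene) | CC(C)=CCBr | starting material
3 | 1-[2,4-dihydroxy-3,5-bis(3-methylbut-2-en-1-yl)phenyl]ethan-1-one | CC(=O)c1cc(CC=C(C)C)c(O)c(CC=C(C)C)c1O | intermediate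
4 | chloromethyl methyl ether (MOMCl) | COCCl | starting material (reagent)
5 | 1-[2-hydroxy-4-(methoxymethoxy)-3,5-bis(3-methylbut-2-en-1-yl)phenyl]ethan-1-one | CC(=O)c1cc(CC=C(C)C)c(OCOC)c(CC=C(C)C)c1O | intermediate
6 | 4-hydroxybenzaldehyde | O=Cc1ccc(O)cc1 | starting material
7 | 4-(methoxymethoxy)benzaldehyde | COCOc1ccc(C=O)cc1 | intermediate
8 | (E)-1-[2-hydroxy-4-(methoxymethoxy)-3,5-bis(3-methylbut-2-en-1-yl)phenyl]-3-[4-(methoxymethoxy)phenyl]prop-2-en-1-one | COCOc1ccc(/C=C/C(=O)c2cc(CC=C(C)C)c(OCOC)c(CC=C(C)C)c2O)cc1 | intermediate
9 | (E)-1-[2,4-dihydroxy-3,5-bis(3-methylbut-2-en-1-yl)phenyl]-3-(4-hydroxyphenyl)prop-2-en-1-one | CC(C)=CCc1cc(C(=O)/C=C/c2ccc(O)cc2)c(O)c(CC=C(C)C)c1O | target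

## Summary
**Total steps:** 5
**Longest linear sequence:** 4 (steps 1 → 2 → 4 → 5); step 3 is a one-step side branch.

**Three steps most likely to fail, with fallbacks:**
1. **Step 1 (double C-prenylation).** Risks are low yield, competing O-prenylation, over-alkylation and a difficult separation. Fallback: a regiospecific iterative aromatic Claisen route. Make the 4-O-(1,1-dimethylallyl) ether (Pd(0)-catalysed O-alkylation with a 2-methylbut-3-en-2-yl carbonate) and rearrange it thermally ([3,3]) to place a linear prenyl ortho to O-4. Repeating this once fills the other ortho position, since C3 and C5 are both ortho to the 4-OH. An alternative is 3,5-diiodination followed by Stille coupling with tributyl(prenyl)stannane.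
2. **Step 5 (acidic MOM removal).** Risks are cyclisation of the ortho-prenyl phenols to 2,2-dimethylchromans and isomerisation of the chalcone to the flavanone. Fallback: carry the two phenols as allyl ethers through the same sequence and remove them under neutral Pd(0) conditions (Pd(PPh3)4, morpholine), so no acid touches the prenyl groups.
3. **Step 4 (Claisen–Schmidt).** Risks are sluggish enolisation of the hindered 2′-phenoxide ketone and partial flavanone formation. Fallback: protect the 2-OH as well (bis-MOM ketone), run a directed aldol (LiHMDS, THF, −78 °C, then **7**), and dehydrate the isolated β-hydroxy ketone (MsCl/Et3N, then DBU) to the (E)-enone.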